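**Assumption:** the target has no stereocentre and no stereogenic double bond (the prenyl alkene carries two identical methyls), so it is achiral and "single enantiomer" needs no stereocontrol.

## Retrosynthetic overview

1. The 2-pyranone is made last. Its C3–C4 bond comes from acylating the enolate of a 3,4-dihydrocoumarin with methylketene dimer (which brings C4, C5, C6, both alkyl groups and the ring O). The lactone then switches from the phenol to the new ring and frees the arene OH.
2. The dihydrocoumarin comes from the Ar–CH2 bond: Pd coupling of a hexasubstituted aryl iodide with the zinc homoenolate of ethyl propanoate (a β-carbanion joined to the aryl iodide carbon). The chain supplies the bridge CH2 plus C3 and C2 of the pyranone and lactonises on the neighbouring OH.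
3. The aryl iodide comes from iodination of the last free ring CH, after C-prenylation between the two OH groups, after Hoesch acylation of 5-methoxyresorcinol.
4. Ring order: benzene ring bought; dihydrocoumarin lactone (temporary, step 4); 2-pyranone (step 6).

## Route

**Step 1**
Reactants: 1 5-methoxybenzene-1,3-diol (5-methoxyresorcinol); 2 2-methylpropanenitrile (isobutyronitrile)
Product: 4 1-(2,4-dihydroxy-6-methoxyphenyl)-2-methylpropan-1-one, via ketiminium chloride 3 (not isolated)
Conditions: ZnCl2 (0.3 equiv), HCl (g), Et2O, 0 °C, 16 h; then H2O, 100 °C, 1 h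
Reagents that add atoms: water, O; hydrogen chloride, Cl (its chloride sits in 3 only)
Why: Houben–Hoesch acylation: the nitrilium electrophile C-acylates the ring para to one OH and ortho to the other (between OH and OMe) without cleaving the methyl ether, and the ketiminium salt hydrolyses to the ketone; the minor 2,6-dihydroxy-4-methoxy isomer is removed by chromatography.

**Step 2**
Reactants: 4 1-(2,4-dihydroxy-6-methoxyphenyl)-2-methylpropan-1-one; 5 1-bromo-3-methylbut-2-ene (prenyl bromide)
Product: 6 1-[2,4-dihydroxy-6-methoxy-3-(3-methylbut-2-en-1-yl)phenyl]-2-methylpropan-1-one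
Conditions: 5 (1.0 equiv), 10% aq KOH (2 equiv), 0 °C → rt
Reagents that add atoms: none
Why: Base-mediated C-prenylation (SN2 C-alkylation of the ambident phenoxide) in water, where hydrogen bonding shields the oxygens; C3, between the two hydroxyls and ortho to the chelated OH, is expected to be the most nucleophilic carbon, and a modest yield is accepted with O-prenyl, C5 and bis-prenyl by-products removed by chromatography.

**Step 3**
Reactants: 6 1-[2,4-dihydroxy-6-methoxy-3-(3-methylbut-2-en-1-yl)phenyl]-2-methylpropan-1-one
Product: 7 1-[2,4-dihydroxy-5-iodo-6-methoxy-3-(3-methylbut-2-en-1-yl)phenyl]-2-methylpropan-1-one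
Conditions: I2 (1.05 equiv), NaHCO3 (1.2 equiv), THF–H2O 1:1, 0 °C, dark
Reagents that add atoms: iodine, II
Why: Electrophilic aromatic iodination through the phenoxide at the only free ring position (C5); the phenoxide carbon should react with iodine much faster than the trisubstituted prenyl alkene, so iodoetherification is held back by using one equivalent at 0 °C.

**Step 4 (key step)**
Reactants: 7 1-[2,4-dihydroxy-5-iodo-6-methoxy-3-(3-methylbut-2-en-1-yl)phenyl]-2-methylpropan-1-one; 8 (3-ethoxy-3-oxopropyl)zinc bromide (0.5 M in THF)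
Product: 10 7-hydroxy-5-methoxy-8-(3-methylbut-2-en-1-yl)-6-(2-methylpropanoyl)-3,4-dihydro-2H-1-benzopyran-2-one, via ethyl arylpropanoate 9 (not isolated)
Conditions: 8 (3.5 equiv), Pd(OAc)2 (5 mol%), SPhos (10 mol%), THF, 25 → 50 °C; aq NH4Cl; then PPTS (10 mol%), PhMe, 90 °C
Reagents that add atoms: none
Why: Negishi cross-coupling of a zinc homoenolate: the chelate-stabilised β-zincio ester (inert to the ketone and to β-elimination) transmetallates to the ArPd(II)I, and Pd/SPhos is known to couple hindered halides and to tolerate free OH groups; the ortho-hydroxy ester then lactonises by acid-catalysed transesterification on the only neighbouring OH, with PPTS mild enough to spare the prenyl group.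

**Step 5**
Reactants: 11 propanoyl chloride (2 equiv)
Product: 13 (Z)-4-ethylidene-3-methyloxetan-2-one (methylketene dimer; racemic), via methylketene 12 (not isolated)
Conditions: Et3N (1.0 equiv), Et2O, 0 °C → rt, 16 h; filter; distil
Reagents that add atoms: none
Why: Dehydrochlorination gives methylketene, which undergoes the known head-to-tail [2+2] ketene dimerisation to the β-lactone; its one stereocentre is racemic and is lost in step 6.

**Step 6**
Reactants: 10 7-hydroxy-5-methoxy-8-(3-methylbut-2-en-1-yl)-6-(2-methylpropanoyl)-3,4-dihydro-2H-1-benzopyran-2-one; 13 (Z)-4-ethylidene-3-methyloxetan-2-one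
Product: 15 6-ethyl-4-hydroxy-3-{[2,4-dihydroxy-6-methoxy-3-(3-methylbut-2-en-1-yl)-5-(2-methylpropanoyl)phenyl]methyl}-5-methyl-2H-pyran-2-one (target), via 3-acylated lactone 14 (not isolated)
Conditions: LiHMDS (2.1 equiv), THF, −78 °C; 13 (1.3 equiv), −78 °C; LiHMDS (1.1 equiv), −78 → 23 °C; 1 M HCl
Reagents that add atoms: none
Why: Proposed new method: the lithium enolate of aryl lactone 10 (the phenol sits as a chelated, unreactive phenoxide) attacks the strained acyl carbon of 13 and ring-opens it to the enolate of 14, whose 5-enolate oxygen then adds 6-exo to the activated aryl ester carbonyl and expels the phenoxide, so the lactone moves from the phenol to the new ring and tautomerises to the aromatic 4-hydroxy-2-pyranone as the thermodynamic sink; the closest known reaction types are C-acylation of enolates by ketene dimers (diketene acetoacetylation, amide opening of methylketene dimer) and base-promoted lactonisation of 3,5-dioxo esters to 4-hydroxy-2-pyranones (Claisen acylation then translactonisation).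

## Compound list

1 | 5-methoxybenzene-1,3-diol | COc1cc(O)cc(O)c1 | starting material
2 | 2-methylpropanenitrile | CC(C)C#N | starting material
3 | 1-(2,4-dihydroxy-6-methoxyphenyl)-2-methylpropan-1-iminium chloride | COc1cc(O)cc(O)c1C(=[NH2+])C(C)C.[Cl-] | intermediate
4 | 1-(2,4-dihydroxy-6-methoxyphenyl)-2-methylpropan-1-one | COc1cc(O)cc(O)c1C(=O)C(C)C | intermediate
5 | 1-bromo-3-methylbut-2-ene | CC(C)=CCBr | starting material
6 | 1-[2,4-dihydroxy-6-methoxy-3-(3-methylbut-2-en-1-yl)phenyl]-2-methylpropan-1-one | COc1cc(O)c(CC=C(C)C)c(O)c1C(=O)C(C)C | intermediate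
7 | 1-[2,4-dihydroxy-5-iodo-6-methoxy-3-(3-methylbut-2-en-1-yl)phenyl]-2-methylpropan-1-one | COc1c(I)c(O)c(CC=C(C)C)c(O)c1C(=O)C(C)C | intermediate
8 | (3-ethoxy-3-oxopropyl)zinc bromide | CCOC(=O)CC[Zn]Br | starting material
9 | ethyl 3-[2,4-dihydroxy-6-methoxy-3-(3-methylbut-2-en-1-yl)-5-(2-methylpropanoyl)phenyl]propanoate | CCOC(=O)CCc1c(O)c(CC=C(C)C)c(O)c(C(=O)C(C)C)c1OC | intermediate
10 | 7-hydroxy-5-methoxy-8-(3-methylbut-2-en-1-yl)-6-(2-methylpropanoyl)-3,4-dihydro-2H-1-benzopyran-2-one | COc1c2CCC(=O)Oc2c(CC=C(C)C)c(O)c1C(=O)C(C)C | intermediate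
11 | propanoyl chloride | CCC(Cl)=O | starting material
12 | methylketene (prop-1-en-1-one) | CC=C=O | intermediate
13 | (Z)-4-ethylidene-3-methyloxetan-2-one, racemic | C/C=C1\OC(=O)C1C | intermediate
14 | 7-hydroxy-5-methoxy-8-(3-methylbut-2-en-1-yl)-3-(2-methyl-3-oxopentanoyl)-6-(2-methylpropanoyl)-3,4-dihydro-2H-1-benzopyran-2-one (formed as its lithium enolate; stereoisomer mixture, both centres lost) | CCC(=O)C(C)C(=O)C1Cc2c(OC)c(C(=O)C(C)C)c(O)c(CC=C(C)C)c2OC1=O | intermediate
15 | 6-ethyl-4-hydroxy-3-{[2,4-dihydroxy-6-methoxy-3-(3-methylbut-2-en-1-yl)-5-(2-methylpropanoyl)phenyl]methyl}-5-methyl-2H-pyran-2-one | CCc1oc(=O)c(Cc2c(O)c(CC=C(C)C)c(O)c(C(=O)C(C)C)c2OC)c(O)c1C | target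

## Summary

Total step count: 6. Longest linear sequence: 5 (steps 1, 2, 3, 4, 6); step 5 is a one-step side branch.

Three steps most likely to fail:

**Step 4 (homoenolate coupling on the unprotected, hexasubstituted iodophenol).** Likely failure modes are protodeiodination back to 6 and quenching of the zinc reagent by the phenols. The fallback sets out from 7 and comes back at 9. Both phenols are acetylated (Ac2O, pyridine, DMAP) to give 1-[2,4-bis(acetyloxy)-5-iodo-6-methoxy-3-(3-methylbut-2-en-1-yl)phenyl]-2-methylpropan-1-one F2. This is a less electron-rich iodide with no acidic protons. It is coupled with 8 (1.5 equiv, Pd(OAc)2/SPhos, THF, 50 °C) to give ethyl 3-[2,4-bis(acetyloxy)-6-methoxy-3-(3-methylbut-2-en-1-yl)-5-(2-methylpropanoyl)phenyl]propanoate F3. K2CO3 in EtOH removes both acetates to give 9, which is lactonised with PPTS as in step 4.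

**Step 6 (one-pot acylation and lactone switch).** Likely failure modes are O-acylation, deprotonation of 13, or fragmentation of the aryl lactone enolate. The fallback sets out from 10 and comes back at 14, using two sequential Claisen acylations with simple propanoyl donors. The enolate of 10 (LiHMDS 3.1 equiv, THF, −78 °C) is acylated with 1-propanoylimidazole to give 7-hydroxy-5-methoxy-8-(3-methylbut-2-en-1-yl)-6-(2-methylpropanoyl)-3-propanoyl-3,4-dihydro-2H-1-benzopyran-2-one F4. Its γ-carbanion (LDA 3.2 equiv, −78 → −20 °C) is then acylated with N-methoxy-N-methylpropanamide to give 14 in the flask. This closes to 15 on warming, with DBU if needed.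

**Step 2 (C-prenylation: O- versus C-alkylation, C3 versus C5, over-alkylation).** The fallback sets out from 4 and comes back at 6. Iodination of 4 (I2, NaHCO3, THF–H2O, 0 °C) is expected to enter at C3, ortho to the chelated hydroxyl, giving 1-(2,4-dihydroxy-3-iodo-6-methoxyphenyl)-2-methylpropan-1-one F1; any C5 iodide is separated. Stille coupling of F1 with tributyl(3-methylbut-2-en-1-yl)stannane (Pd(PPh3)4, DMF, 80 °C) then gives 6. The prenyl group is fixed at the halogen-bearing carbon, so O-alkylation and bis-alkylation cannot occur.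

## Further compounds

F1 | step 2 | 1-(2,4-dihydroxy-3-iodo-6-methoxyphenyl)-2-methylpropan-1-one | COc1cc(O)c(I)c(O)c1C(=O)C(C)C
F2 | step 4 | 1-[2,4-bis(acetyloxy)-5-iodo-6-methoxy-3-(3-methylbut-2-en-1-yl)phenyl]-2-methylpropan-1-one | COc1c(I)c(OC(C)=O)c(CC=C(C)C)c(OC(C)=O)c1C(=O)C(C)C
F3 | step 4 | ethyl 3-[2,4-bis(acetyloxy)-6-methoxy-3-(3-methylbut-2-en-1-yl)-5-(2-methylpropanoyl)phenyl]propanoate | CCOC(=O)CCc1c(OC(C)=O)c(CC=C(C)C)c(OC(C)=O)c(C(=O)C(C)C)c1OC
F4 | step 6 | 7-hydroxy-5-methoxy-8-(3-methylbut-2-en-1-yl)-6-(2-methylpropanoyl)-3-propanoyl-3,4-dihydro-2H-1-benzopyran-2-one | CCC(=O)C1Cc2c(OC)c(C(=O)C(C)C)c(O)c(CC=C(C)C)c2OC1=O
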